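## Retrosynthetic overview
1. C7–OH: target ⇒ 7-deoxy phenol through the ring-A p-quinone methide. This is an anodic dehydrogenation, and water then adds anti to the C8 aryloxy group to give the erythro product.
2. All O-benzyl groups come off in one hydrogenolysis. C1'–C7' ⇒ ring-B aryl bromide (used as ArLi) + (S)-benzyl glycidyl ether, so C8' is bought.
3. C8–O4' ⇒ Mitsunobu inversion of an (R)-carbinol with 4-bromo-2,6-dimethoxyphenol.
4. C1–C7 ⇒ ring-A aryl Grignard + (R)-benzyl glycidyl ether, so C8 is bought.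
5. No ring is formed. Both arenes come from the same commercial bromophenol.

Assumption: neolignan numbering is used (C7–C9 on the phenolic ring A, C7'–C9' on ring B). The SMILES reads (7S,8R,8'S), which is erythro. Both enantiomers of benzyl glycidyl ether are taken as cheap catalogue chiral building blocks.

Note: no bond to C8 changes after the etherification. Its descriptor switches from S to R in the last step only because C7 gains oxygen and then outranks C9.

## Route

Step 1
Reactants: 1 4-bromo-2,6-dimethoxyphenol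
Product: 2 2-(benzyloxy)-5-bromo-1,3-dimethoxybenzene
Conditions: BnBr, K2CO3, DMF, rt
Reagents that add atoms: benzyl bromide BrCc1ccccc1
Why: Williamson ether synthesis masks the ring-A phenol so that it survives the organometallic step and cannot compete in the later etherification; no stereocenter is involved.

Step 2
Reactants: 2 2-(benzyloxy)-5-bromo-1,3-dimethoxybenzene; 3 (R)-benzyl glycidyl ether
Product: 5 (2R)-1-(benzyloxy)-3-[4-(benzyloxy)-3,5-dimethoxyphenyl]propan-2-ol, via arylmagnesium bromide 4 (not isolated)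
Conditions: Mg (I2 cat.), THF, 45 °C; then CuI (10 mol %), 3, −30 → 0 °C; aq NH4Cl
Reagents that add atoms: none
Why: Cu(I)-catalysed Grignard opening of a terminal epoxide is an SN2 attack at the CH2 terminus, so the C–O bond at the stereocenter is untouched and the (R) configuration of 3 is carried over.

Step 3
Reactants: 5 (2R)-1-(benzyloxy)-3-[4-(benzyloxy)-3,5-dimethoxyphenyl]propan-2-ol; 1 4-bromo-2,6-dimethoxyphenol
Product: 6 2-(benzyloxy)-5-[(2S)-3-(benzyloxy)-2-(4-bromo-2,6-dimethoxyphenoxy)propyl]-1,3-dimethoxybenzene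
Conditions: 1 (1.3 equiv), PPh3, DIAD, toluene (1 M), 0 °C → rt
Reagents that add atoms: none
Why: Mitsunobu etherification forms C8–O4' by SN2 inversion (R → S) of the only free hydroxyl, and the 4-bromo group makes the hindered phenol more acidic and serves as the handle for step 4.

Step 4
Reactants: 6 2-(benzyloxy)-5-[(2S)-3-(benzyloxy)-2-(4-bromo-2,6-dimethoxyphenoxy)propyl]-1,3-dimethoxybenzene; 7 (S)-benzyl glycidyl ether
Product: 9 (2S)-1-(benzyloxy)-3-[4-({(2S)-1-(benzyloxy)-3-[4-(benzyloxy)-3,5-dimethoxyphenyl]propan-2-yl}oxy)-3,5-dimethoxyphenyl]propan-2-ol, via aryllithium 8 (not isolated)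
Conditions: n-BuLi (1.05 equiv), THF, −78 °C; then 7, BF3·OEt2, −78 °C; aqueous work-up
Reagents that add atoms: none
Why: Bromine–lithium exchange followed by BF3-promoted epoxide opening at the terminal carbon leaves the epoxide stereocenter untouched, so C8' is (S) as bought in 7, and C8 is not affected at −78 °C.

Step 5
Reactants: 9 (2S)-1-(benzyloxy)-3-[4-({(2S)-1-(benzyloxy)-3-[4-(benzyloxy)-3,5-dimethoxyphenyl]propan-2-yl}oxy)-3,5-dimethoxyphenyl]propan-2-ol
Product: 10 (2S)-3-[4-({(2S)-1-hydroxy-3-(4-hydroxy-3,5-dimethoxyphenyl)propan-2-yl}oxy)-3,5-dimethoxyphenyl]propane-1,2-diol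
Conditions: H2 (1 atm), 10 % Pd/C, EtOH–EtOAc, rt
Reagents that add atoms: none
Why: Catalytic hydrogenolysis removes all three O-benzyl groups at once, and because C7 has no oxygen yet and the C8–OAr bond is only homobenzylic, nothing else can be cleaved.

Step 6
Reactants: 10 (2S)-3-[4-({(2S)-1-hydroxy-3-(4-hydroxy-3,5-dimethoxyphenyl)propan-2-yl}oxy)-3,5-dimethoxyphenyl]propane-1,2-diol
Product: 12 (1S,2R)-2-{4-[(2S)-2,3-dihydroxypropyl]-2,6-dimethoxyphenoxy}-1-(4-hydroxy-3,5-dimethoxyphenyl)propane-1,3-diol, via p-quinone methide 11 (not isolated)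
Conditions: RVC anode / Pt cathode, divided cell, +0.55 V vs Ag/AgCl, 2.0 F/mol, 10 mM in acetone–0.1 M phosphate buffer pH 7 (1:1), NaClO4, 0 °C, Ar; current off, citric acid to pH 4, rt, 2 h
Reagents that add atoms: water O
Why: Proposed new method: anodic dehydrogenative benzylic C–H hydroxylation of an unprotected 7-deoxy-8-O-4' neolignan; at the first phenol wave only the free syringyl phenol of ring A is oxidised (ring B is a trialkoxyarene roughly 0.7 V harder, and the alcohols are inert); proton-coupled loss of one electron gives the ortho-blocked phenoxyl radical, which by a second oxidation or by radical disproportionation loses C7–H as a proton to give p-quinone methide 11; 11 persists at pH 7 and 0 °C, so the oxidisable product forms only after the current is off, when mild acid triggers 1,6-addition of water at C7; in the allylic-strain-minimised conformer (C8–H eclipsing the exocyclic C=C) the bulky 2,6-dimethoxyaryloxy group covers one face, so water adds anti to it and the bought C8 center sets 7S (erythro, expected about 3–4:1, threo isomer removed by chromatography); the closest known reaction types are Ag2O, DDQ or anodic dehydrogenation of 4-alkyl-2,6-disubstituted phenols to quinone methides with solvent capture, and the erythro-selective hydration of lignin β-syringyl-ether quinone methides.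

## Compound list
1 | 4-bromo-2,6-dimethoxyphenol | COc1cc(Br)cc(OC)c1O | starting material
2 | 2-(benzyloxy)-5-bromo-1,3-dimethoxybenzene | COc1cc(Br)cc(OC)c1OCc1ccccc1 | intermediate
3 | (R)-benzyl glycidyl ether, (2R)-2-[(benzyloxy)methyl]oxirane | C1O[C@H]1COCc1ccccc1 | starting material
4 | [4-(benzyloxy)-3,5-dimethoxyphenyl]magnesium bromide (not isolated) | COc1cc([Mg]Br)cc(OC)c1OCc1ccccc1 | intermediate
5 | (2R)-1-(benzyloxy)-3-[4-(benzyloxy)-3,5-dimethoxyphenyl]propan-2-ol | COc1cc(C[C@@H](O)COCc2ccccc2)cc(OC)c1OCc1ccccc1 | intermediate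
6 | 2-(benzyloxy)-5-[(2S)-3-(benzyloxy)-2-(4-bromo-2,6-dimethoxyphenoxy)propyl]-1,3-dimethoxybenzene | COc1cc(C[C@H](Oc2c(OC)cc(Br)cc2OC)COCc2ccccc2)cc(OC)c1OCc1ccccc1 | intermediate
7 | (S)-benzyl glycidyl ether, (2S)-2-[(benzyloxy)methyl]oxirane | C1O[C@@H]1COCc1ccccc1 | starting material
8 | ring-B aryllithium from 6, Li in place of Br (not isolated) | COc1cc(C[C@H](Oc2c(OC)cc([Li])cc2OC)COCc2ccccc2)cc(OC)c1OCc1ccccc1 | intermediate
9 | (2S)-1-(benzyloxy)-3-[4-({(2S)-1-(benzyloxy)-3-[4-(benzyloxy)-3,5-dimethoxyphenyl]propan-2-yl}oxy)-3,5-dimethoxyphenyl]propan-2-ol | COc1cc(C[C@H](Oc2c(OC)cc(C[C@H](O)COCc3ccccc3)cc2OC)COCc2ccccc2)cc(OC)c1OCc1ccccc1 | intermediate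
10 | (2S)-3-[4-({(2S)-1-hydroxy-3-(4-hydroxy-3,5-dimethoxyphenyl)propan-2-yl}oxy)-3,5-dimethoxyphenyl]propane-1,2-diol (7-deoxy compound) | COc1cc(C[C@H](Oc2c(OC)cc(C[C@H](O)CO)cc2OC)CO)cc(OC)c1O | intermediate
11 | 4-[(2S)-2-{4-[(2S)-2,3-dihydroxypropyl]-2,6-dimethoxyphenoxy}-3-hydroxypropylidene]-2,6-dimethoxycyclohexa-2,5-dien-1-one (not isolated) | COC1=CC(=C[C@H](Oc2c(OC)cc(C[C@H](O)CO)cc2OC)CO)C=C(OC)C1=O | intermediate
12 | (1S,2R)-2-{4-[(2S)-2,3-dihydroxypropyl]-2,6-dimethoxyphenoxy}-1-(4-hydroxy-3,5-dimethoxyphenyl)propane-1,3-diol, (7S,8R,8'S) | COc1cc([C@H](O)[C@@H](CO)Oc2c(OC)cc(C[C@H](O)CO)cc2OC)cc(OC)c1O | target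

## Totals and risks
Total step count: 6. Longest linear sequence: 6 (1 → 2 → 5 → 6 → 9 → 10 → 12).

**Step 6 (the new step).**
- Risks: over-oxidation of the product phenol to the ketone or to aryl–alkyl cleavage, electrode fouling by phenoxyl coupling, and only modest facial selectivity.
- Fallback: sets out from 10 and returns at 12. It gives up the C–H hydroxylation and sets C7 by hydride delivery. DDQ (2.2 equiv) in dioxane–water 9:1 at rt drives the 4-alkylphenol deliberately through to the aryl ketone (2R)-2-{4-[(2S)-2,3-dihydroxypropyl]-2,6-dimethoxyphenoxy}-3-hydroxy-1-(4-hydroxy-3,5-dimethoxyphenyl)propan-1-one F1. This is the known benzylic oxidation of p-alkylphenols, and over-oxidation is no longer a concern. F1 is kept away from base and used at once. Zn(BH4)2 in THF at −20 °C then reduces it under Cram-chelate control, the classical erythro-selective reduction of α-aryloxy ketones, to 12.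

**Step 3.**
- Risks: a hindered 2,6-disubstituted phenol on a secondary carbinol, elimination to the cinnamyl ether, and participation of the electron-rich β-aryl group that would erode the inversion.
- Fallback: sets out from 4 and returns at 6. It moves the substitution to an α-ester carbon, where SN2 is accelerated and ionisation is suppressed.
  - Grignard 4 opens commercial methyl (R)-glycidate (COC(=O)[C@H]1CO1, L-serine derived) at C3 with CuBr·SMe2 in THF at −40 °C. This gives methyl (2R)-3-[4-(benzyloxy)-3,5-dimethoxyphenyl]-2-hydroxypropanoate F2.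
  - A lactate-type Mitsunobu reaction with 1 (PPh3, DIAD, THF) gives, with inversion, methyl (2S)-3-[4-(benzyloxy)-3,5-dimethoxyphenyl]-2-(4-bromo-2,6-dimethoxyphenoxy)propanoate F3.
  - LiBH4 in THF–MeOH at 0 °C gives (2S)-3-[4-(benzyloxy)-3,5-dimethoxyphenyl]-2-(4-bromo-2,6-dimethoxyphenoxy)propan-1-ol F4.
  - NaH and BnBr in DMF at 0 °C give 6.

**Step 4.**
- Risks: organolithium chemistry on an advanced intermediate, namely protonation of 8, butylation by n-BuBr, BF3-induced epoxide rearrangement, and base-induced loss of the C8 aryloxide.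
- Fallback: sets out from 6 and returns at 10. It replaces the polar epoxide opening by a radical cross-electrophile coupling with a different C3 building block.
  - Compound 6 and commercial (R)-4-(bromomethyl)-2,2-dimethyl-1,3-dioxolane (BrC[C@H]1COC(C)(C)O1, from (S)-solketal) are coupled under known Ni/photoredox silyl-radical conditions: Ir[dF(CF3)ppy]2(dtbbpy)PF6, NiCl2·glyme/dtbbpy, (TMS)3SiH, Na2CO3, DME, blue LED.
  - The product is (4S)-4-[4-({(2S)-1-(benzyloxy)-3-[4-(benzyloxy)-3,5-dimethoxyphenyl]propan-2-yl}oxy)-3,5-dimethoxybenzyl]-2,2-dimethyl-1,3-dioxolane F5. The stereocenter sits next to the radical carbon, not on it, so it is retained.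
  - H2 and Pd/C in THF–1 M aq HCl (10:1) at rt then remove both benzyl groups and the acetonide to give 10.

## Further compounds
F1 | step 6 | (2R)-2-{4-[(2S)-2,3-dihydroxypropyl]-2,6-dimethoxyphenoxy}-3-hydroxy-1-(4-hydroxy-3,5-dimethoxyphenyl)propan-1-one | COc1cc(C(=O)[C@@H](CO)Oc2c(OC)cc(C[C@H](O)CO)cc2OC)cc(OC)c1O
F2 | step 3 | methyl (2R)-3-[4-(benzyloxy)-3,5-dimethoxyphenyl]-2-hydroxypropanoate | COc1cc(C[C@@H](O)C(=O)OC)cc(OC)c1OCc1ccccc1
F3 | step 3 | methyl (2S)-3-[4-(benzyloxy)-3,5-dimethoxyphenyl]-2-(4-bromo-2,6-dimethoxyphenoxy)propanoate | COc1cc(C[C@H](Oc2c(OC)cc(Br)cc2OC)C(=O)OC)cc(OC)c1OCc1ccccc1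
F4 | step 3 | (2S)-3-[4-(benzyloxy)-3,5-dimethoxyphenyl]-2-(4-bromo-2,6-dimethoxyphenoxy)propan-1-ol | COc1cc(C[C@H](Oc2c(OC)cc(Br)cc2OC)CO)cc(OC)c1OCc1ccccc1
F5 | step 4 | (4S)-4-[4-({(2S)-1-(benzyloxy)-3-[4-(benzyloxy)-3,5-dimethoxyphenyl]propan-2-yl}oxy)-3,5-dimethoxybenzyl]-2,2-dimethyl-1,3-dioxolane | COc1cc(C[C@H](Oc2c(OC)cc(C[C@H]3COC(C)(C)O3)cc2OC)COCc2ccccc2)cc(OC)c1OCc1ccccc1
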